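**Plan**

- Retrosynthesis: the two phenolic O–H groups flanking the ketone go back to O–CH3 (ether cleavage last). The aryl–C(=O) bond is cut next (Friedel–Crafts acylation), and the pyrone is cut last across C4–C5 and O1–C2.
- Enabling feature: in the 4-hydroxy-2-pyrone ring, C5 (methyl), C6 (ethyl) and O1 are the enol of symmetrical 3-pentanone, while C2, C3 and C4 are a malonyl unit whose central carbon C3 carries the arylmethyl group.
- Forward: the benzene ring is bought as 2,4,6-trimethoxybenzaldehyde and joined to a malonate (Knoevenagel condensation, hydrogenation). The malonyl dichloride and the silyl enol ether of 3-pentanone then close the pyrone, the only ring that is made. Acylation of the open arene position and double O-demethylation finish the route.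
- Stereochemistry: the single stereocentre (R, alpha to the aryl ketone) is bought as (R)-2-methylbutanoic acid and carried in as its acid chloride; no bond at that carbon is made or broken.

Key step: step 5

Remark: (R)-2-methylbutanoic acid is taken to be available in enantiopure form, and the silyl enol ether of 3-pentanone is drawn as its Z isomer although either geometry leads to the same pyrone.

**Route**

Step 1
Reactants: 1 2,4,6-trimethoxybenzaldehyde; 2 dibenzyl malonate
Product: 3 dibenzyl 2-(2,4,6-trimethoxybenzylidene)malonate
Conditions: piperidine (0.2 equiv), AcOH (0.2 equiv), toluene, reflux, Dean–Stark trap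
Reagents that add atoms: none
Why: Knoevenagel condensation, in which the piperidine-derived iminium ion of the electron-rich, doubly ortho-substituted aldehyde is attacked by the malonate enol and azeotropic removal of water drives the reaction to completion; the two ester groups are identical, so no alkene isomers arise.

Step 2
Reactants: 3 dibenzyl 2-(2,4,6-trimethoxybenzylidene)malonate
Product: 5 2-(2,4,6-trimethoxybenzyl)malonic acid, via dibenzyl 2-(2,4,6-trimethoxybenzyl)malonate 4 (not isolated)
Conditions: H2 (1 atm), 10% Pd/C, EtOAc–EtOH, rt; concentration below 40 °C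
Reagents that add atoms: none
Why: Catalytic hydrogenation saturates the electron-poor alkene to 4 and the same catalyst hydrogenolyses both benzyl esters, so the malonic acid is freed under neutral conditions at room temperature, where it should not decarboxylate.

Step 3
Reactants: 5 2-(2,4,6-trimethoxybenzyl)malonic acid
Product: 6 2-(2,4,6-trimethoxybenzyl)malonyl dichloride
Conditions: (COCl)2 (2.5 equiv), DMF (cat.), CH2Cl2, 0 °C → rt; volatiles removed, crude used at once
Reagents that add atoms: oxalyl chloride, O=C(Cl)C(Cl)=O
Why: Acid chloride formation through the Vilsmeier-type chloroiminium catalyst should convert both carboxyl groups at 0 °C much faster than the reagent attacks the arene CH positions, and the two ortho methoxy groups rule out intramolecular Friedel–Crafts acylation.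

Step 4
Reactants: 7 3-pentanone
Product: 8 (Z)-3-(trimethylsilyloxy)pent-2-ene
Conditions: Me3SiCl (1.2 equiv), Et3N (2.4 equiv), DMF, 80 °C; pentane extraction, distillation
Reagents that add atoms: chlorotrimethylsilane, C[Si](C)(C)Cl
Why: Silyl enol ether formation under equilibrating conditions gives a single constitutional isomer from the symmetrical ketone, mainly as the Z enol ether, and the alkene geometry is erased later in the aromatic pyrone.

Step 5
Reactants: 6 2-(2,4,6-trimethoxybenzyl)malonyl dichloride; 8 (Z)-3-(trimethylsilyloxy)pent-2-ene
Product: 10 6-ethyl-4-hydroxy-5-methyl-3-(2,4,6-trimethoxybenzyl)-2H-pyran-2-one, via 4-methyl-3,5-dioxo-2-(2,4,6-trimethoxybenzyl)heptanoyl chloride 9 (not isolated)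
Conditions: 8 (1.5 equiv), Et2O, −78 °C → rt, 12 h; then H2O
Reagents that add atoms: none
Why: The nucleophilic CH carbon of 8 attacks one acyl chloride of 6 (or the chlorocarbonylketene that 6 forms by loss of HCl), which makes the C4–C5 bond and, after loss of Me3SiCl, gives the diketo acid chloride 9. The enol oxygen of the ethyl ketone in 9 then adds to the remaining COCl carbon and expels chloride, a 6-exo-trig lactonisation that makes the O1–C2 bond, and enolisation of the resulting pyran-2,4-dione gives the aromatic 4-hydroxy-2-pyrone 10. The closest known reaction type is the cyclocondensation of malonyl dichlorides or chlorocarbonylketenes with silyl enol ethers and ketones to 4-hydroxy-2-pyrones. No stereocentre is created, and the two stereogenic carbons of 9 become trigonal in 10. The step needs one acylation at carbon and one at oxygen of the same enol unit instead of intermolecular oligomerisation: carbon attack first follows from the carbon nucleophilicity of the silyl enol ether, the second acylation is intramolecular and six-membered, and even the reverse order would close to the same pyrone. Regiochemistry is not in question because 3-pentanone is symmetrical, and the two methoxy groups ortho to the benzylic carbon block any cyclisation of an acyl chloride onto the arene.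

Step 6
Reactants: 11 (R)-2-methylbutanoic acid
Product: 12 (R)-2-methylbutanoyl chloride
Conditions: (COCl)2 (1.05 equiv), DMF (cat.), CH2Cl2, 0 °C → rt; excess reagent and solvent distilled off
Reagents that add atoms: oxalyl chloride, O=C(Cl)C(Cl)=O
Why: Acid chloride formation with Vilsmeier-type catalysis takes place at the carboxyl carbon only, and in the absence of base no ketene forms, so the alpha stereocentre should keep its R configuration.

Step 7
Reactants: 10 6-ethyl-4-hydroxy-5-methyl-3-(2,4,6-trimethoxybenzyl)-2H-pyran-2-one; 12 (R)-2-methylbutanoyl chloride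
Product: 13 6-ethyl-4-hydroxy-5-methyl-3-{2,4,6-trimethoxy-3-[(2R)-2-methylbutanoyl]benzyl}-2H-pyran-2-one
Conditions: 12 (2 equiv), TiCl4 (3 equiv), CH2Cl2, −20 → 0 °C; then ice-cold 1 M HCl
Reagents that add atoms: none
Why: Friedel–Crafts acylation, in which the acylium ion from 12 and TiCl4 attacks one of the two equivalent open arene carbons (each activated by two ortho and one para methoxy group), the new ketone deactivates the ring against a second acylation, excess TiCl4 ties up the acidic pyrone hydroxyl, pyrone C3 and C5 are substituted, and the stereocentre is brought in unchanged from 12, the low temperature limiting acid-promoted enolisation.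

Step 8
Reactants: 13 6-ethyl-4-hydroxy-5-methyl-3-{2,4,6-trimethoxy-3-[(2R)-2-methylbutanoyl]benzyl}-2H-pyran-2-one
Product: 15 3-{2,4-dihydroxy-6-methoxy-3-[(2R)-2-methylbutanoyl]benzyl}-6-ethyl-4-hydroxy-5-methyl-2H-pyran-2-one, via bis(dichloroboryl) ether 14 (not isolated)
Conditions: BCl3 (1 M in CH2Cl2, 6 equiv), CH2Cl2, −78 °C → rt; then H2O, 0 °C
Reagents that add atoms: none
Why: Chelation-directed aryl methyl ether cleavage, in which BCl3 held between the ketone oxygen and a flanking methoxy oxygen is opened by SN2 attack of chloride at methyl on each side in turn to give the boron aryloxide 14, whereas the third methoxy group is para to the ketone, cannot chelate and is the least basic ether oxygen, and aqueous work-up should free the two phenols without touching the stereocentre.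

**Compound list**

1 | 2,4,6-trimethoxybenzaldehyde | COc1cc(OC)c(C=O)c(OC)c1 | starting material
2 | dibenzyl malonate | O=C(CC(=O)OCc1ccccc1)OCc1ccccc1 | starting material
3 | dibenzyl 2-(2,4,6-trimethoxybenzylidene)malonate | COc1cc(OC)c(C=C(C(=O)OCc2ccccc2)C(=O)OCc2ccccc2)c(OC)c1 | intermediate
4 | dibenzyl 2-(2,4,6-trimethoxybenzyl)malonate | COc1cc(OC)c(CC(C(=O)OCc2ccccc2)C(=O)OCc2ccccc2)c(OC)c1 | intermediate (not isolated)
5 | 2-(2,4,6-trimethoxybenzyl)malonic acid | COc1cc(OC)c(CC(C(O)=O)C(O)=O)c(OC)c1 | intermediate
6 | 2-(2,4,6-trimethoxybenzyl)malonyl dichloride | COc1cc(OC)c(CC(C(Cl)=O)C(Cl)=O)c(OC)c1 | intermediate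
7 | 3-pentanone | CCC(=O)CC | starting material
8 | (Z)-3-(trimethylsilyloxy)pent-2-ene | C/C=C(\O[Si](C)(C)C)CC | intermediate
9 | 4-methyl-3,5-dioxo-2-(2,4,6-trimethoxybenzyl)heptanoyl chloride (mixture of stereoisomers) | CCC(=O)C(C)C(=O)C(Cc1c(OC)cc(OC)cc1OC)C(Cl)=O | intermediate (not isolated)
10 | 6-ethyl-4-hydroxy-5-methyl-3-(2,4,6-trimethoxybenzyl)-2H-pyran-2-one | CCc1oc(=O)c(Cc2c(OC)cc(OC)cc2OC)c(O)c1C | intermediate
11 | (R)-2-methylbutanoic acid | CC[C@@H](C)C(O)=O | starting material
12 | (R)-2-methylbutanoyl chloride | CC[C@@H](C)C(Cl)=O | intermediate
13 | 6-ethyl-4-hydroxy-5-methyl-3-{2,4,6-trimethoxy-3-[(2R)-2-methylbutanoyl]benzyl}-2H-pyran-2-one | CCc1oc(=O)c(Cc2c(OC)cc(OC)c(C(=O)[C@H](C)CC)c2OC)c(O)c1C | intermediate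
14 | 3-{2,4-bis[(dichloroboranyl)oxy]-6-methoxy-3-[(2R)-2-methylbutanoyl]benzyl}-6-ethyl-4-hydroxy-5-methyl-2H-pyran-2-one | CCc1oc(=O)c(Cc2c(OC)cc(OB(Cl)Cl)c(C(=O)[C@H](C)CC)c2OB(Cl)Cl)c(O)c1C | intermediate (not isolated)
15 | 3-{2,4-dihydroxy-6-methoxy-3-[(2R)-2-methylbutanoyl]benzyl}-6-ethyl-4-hydroxy-5-methyl-2H-pyran-2-one | CCc1oc(=O)c(Cc2c(OC)cc(O)c(C(=O)[C@H](C)CC)c2O)c(O)c1C | target

**Step count**

Total steps: 8. Longest linear sequence: 6 (steps 1, 2, 3, 5, 7, 8, from 2,4,6-trimethoxybenzaldehyde).

**Steps most likely to fail**

Step 5. The annulation may lose material to intermolecular acylation and oligomers, to self-condensation of the ketene derived from 6, or to protodesilylation of 8 by the HCl released before it is acylated. The fallback sets out from 8 and 1 and comes back to the route at 10. Unsubstituted malonyl dichloride and 8 in Et2O at −78 °C → rt should give 6-ethyl-4-hydroxy-5-methyl-2H-pyran-2-one F1 by the same C4–C5 and O1–C2 ring closure in its simplest and best-documented form. F1, aldehyde 1 and Hantzsch ester (diethyl 2,6-dimethyl-1,4-dihydropyridine-3,5-dicarboxylate) with catalytic L-proline in EtOH at rt should then condense to 6-ethyl-5-methyl-3-(2,4,6-trimethoxybenzylidene)-2H-pyran-2,4(3H)-dione F2, which is reduced in the same flask by hydride transfer to 10. This is the known three-component reductive alkylation of cyclic 1,3-dicarbonyl compounds; having the hydride donor present from the start suppresses addition of a second pyrone to F2.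

Step 7. The Lewis acid may erode the configuration alpha to the carbonyl (enolisation of the complexed ketone or ketene formation from the acylium ion). It may also divert the acyl chloride to the pyrone oxygen, induce ipso attack with loss of the arylmethyl bridge, or start ether cleavage early. The fallback sets out from 10 and acid 11, bypasses 12, and comes back at 13. Acid 11 and trifluoroacetic anhydride in CH2Cl2 at 0 °C should give (2R)-2-methylbutanoic trifluoroacetic anhydride F3, which acylates the trimethoxyarene position of 10 without any metal halide (a little 85% H3PO4 as promoter if needed). Acylation of highly activated arenes by carboxylic acids through their mixed trifluoroacetic anhydrides is established chemistry.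

Step 8. The second ether cleavage may stall once the first boron chelate has locked the carbonyl, forcing may let cleavage stray to the methoxy group para to the ketone, and long exposure to the Lewis acid may epimerise the alpha stereocentre or cleave the arylmethyl bridge. The fallback sets out from 13 and comes back at 15 by dividing the transformation into two separately controlled single cleavages. BCl3 (about 2 equiv) in CH2Cl2 at −78 °C with a cold quench should stop after the first, dependable chelation-controlled cleavage and give 6-ethyl-4-hydroxy-3-{2-hydroxy-4,6-dimethoxy-3-[(2R)-2-methylbutanoyl]benzyl}-5-methyl-2H-pyran-2-one F4 and/or its regioisomer 6-ethyl-4-hydroxy-3-{4-hydroxy-2,6-dimethoxy-3-[(2R)-2-methylbutanoyl]benzyl}-5-methyl-2H-pyran-2-one F5, isolated together. The remaining ether flanking the ketone in each is then cleaved with the more oxophilic AlCl3 in CH2Cl2 at 0 °C → rt, monitored to stop before the para methoxy group reacts. Both monophenols converge on 15.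

Further compounds
F1 | step 5 | 6-ethyl-4-hydroxy-5-methyl-2H-pyran-2-one | CCc1oc(=O)cc(O)c1C
F2 | step 5 | 6-ethyl-5-methyl-3-(2,4,6-trimethoxybenzylidene)-2H-pyran-2,4(3H)-dione | CCC1=C(C)C(=O)C(=Cc2c(OC)cc(OC)cc2OC)C(=O)O1
F3 | step 7 | (2R)-2-methylbutanoic trifluoroacetic anhydride | CC[C@@H](C)C(=O)OC(=O)C(F)(F)F
F4 | step 8 | 6-ethyl-4-hydroxy-3-{2-hydroxy-4,6-dimethoxy-3-[(2R)-2-methylbutanoyl]benzyl}-5-methyl-2H-pyran-2-one | CCc1oc(=O)c(Cc2c(OC)cc(OC)c(C(=O)[C@H](C)CC)c2O)c(O)c1C
F5 | step 8 | 6-ethyl-4-hydroxy-3-{4-hydroxy-2,6-dimethoxy-3-[(2R)-2-methylbutanoyl]benzyl}-5-methyl-2H-pyran-2-one | CCc1oc(=O)c(Cc2c(OC)cc(O)c(C(=O)[C@H](C)CC)c2OC)c(O)c1C
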